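**Retrosynthetic overview**
1. Salimabromide 25 ⇐ dibromination at arene C6 and C8 of enone 24 ⇐ singlet-oxygen ene/dehydration of cycloheptene 21 ⇐ ring-closing metathesis of the vinyl and allyl groups of cis-lactone 20 (seven-membered ring, formed last).
2. 20 ⇐ conjugate reduction of butenolide 19, which sets the benzylic CH and the lactone α-CH from the face opposite both side chains.
3. Strategic feature: the lactone C=O carbon is the only atom between the α-CH of the six-membered carbocycle (neopentyl, next to the methyl-bearing quaternary carbon) and the ring oxygen on the O-methine, so it is excised as carbon monoxide: 19 ⇐ hydroxy vinyl bromide 17 + CO 18 (lactone ring, formed second).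
4. 17 ⇐ asymmetric vinylation of β-bromo enal 16 ⇐ bromoformylation of 2-tetralone 14 ⇐ epoxidation/Meinwald rearrangement of dihydronaphthalene 12 ⇐ amide reduction/Wittig ⇐ Eschenmoser–Claisen rearrangement of allylic alcohol 7 (quaternary stereocentre).
5. 7 ⇐ CBS reduction of 3-methyl enone 6 ⇐ tetralone 3 ⇐ Friedel–Crafts annulation of ethylbenzene 1 with lactone 2 (carbocyclic six-membered ring, formed first).

Key step: step 13

Assumption: the sense of induction of the (R)-CBS catalyst (step 5) and of (+)-MIB (step 12) is assigned by analogy with 1-tetralone and benzaldehyde, the other catalyst enantiomer being used if either proves opposite; the epoxide carbons of 13 and the peroxide-bearing carbon of 22 and 23 carry no defined configuration because they are destroyed in the next operation.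

**Step 1**
Reactants: 1 ethylbenzene; 2 5,5-dimethyldihydrofuran-2(3H)-one
Product: 3 7-ethyl-4,4-dimethyl-3,4-dihydronaphthalen-1(2H)-one
Conditions: AlCl3 (2.5 equiv), ethylbenzene (excess, as solvent), 0 °C to 60 °C; poured onto ice
Reagents that add atoms: none
Why: AlCl3 opens the lactone to a tertiary carbocation that alkylates ethylbenzene para to the ethyl group, and the resulting arylpentanoic acid acylates the ring ortho to the new quaternary carbon (Friedel–Crafts alkylation–acylation cascade), which places the ethyl group at C7.

**Step 2**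
Reactants: 3 7-ethyl-4,4-dimethyl-3,4-dihydronaphthalen-1(2H)-one
Product: 4 7-ethyl-4,4-dimethylnaphthalen-1(4H)-one
Conditions: Pd(O2CCF3)2 (5 mol %), DMSO (10 mol %), O2 (1 atm), AcOH, 80 °C
Reagents that add atoms: none
Why: Aerobic palladium-catalysed α,β-dehydrogenation (a direct Saegusa-type oxidation through a divalent palladium enolate and β-hydride elimination) should give the enone, and the C4 gem-dimethyl group stops the ring from aromatising.

**Step 3**
Reactants: 4 7-ethyl-4,4-dimethylnaphthalen-1(4H)-one
Product: 5 [(7-ethyl-3,4,4-trimethyl-3,4-dihydronaphthalen-1-yl)oxy]trimethylsilane (racemic at C3)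
Conditions: Me2CuLi (from MeLi and CuI, 1.5 equiv), Me3SiCl (3 equiv), THF, −78 °C to −20 °C; Et3N, cold aqueous work-up
Reagents that add atoms: methyllithium, [Li]C; chlorotrimethylsilane, C[Si](C)(C)Cl
Why: Cuprate conjugate addition accelerated by Me3SiCl puts the methyl group on C3 next to the quaternary carbon and traps the enolate as its silyl enol ether; the new C3 centre is racemic and is erased in step 4.

**Step 4**
Reactants: 5 [(7-ethyl-3,4,4-trimethyl-3,4-dihydronaphthalen-1-yl)oxy]trimethylsilane
Product: 6 7-ethyl-3,4,4-trimethylnaphthalen-1(4H)-one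
Conditions: Pd(OAc)2 (10 mol %), O2 (1 atm), DMSO, 50 °C
Reagents that add atoms: none
Why: Saegusa–Ito oxidation, in which the silyl enol ether gives a divalent palladium enolate and β-hydride elimination of the only β-hydrogen (C3–H) returns the enone with the methyl group now on the double bond.

**Step 5**
Reactants: 6 7-ethyl-3,4,4-trimethylnaphthalen-1(4H)-one
Product: 7 (1S)-7-ethyl-3,4,4-trimethyl-1,4-dihydronaphthalen-1-ol
Conditions: (R)-2-methyl-CBS-oxazaborolidine (10 mol %), BH3·SMe2 (0.7 equiv), THF, −20 °C; MeOH, then water
Reagents that add atoms: none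
Why: Corey–Bakshi–Shibata reduction gives 1,2-reduction only, and the benzo flank with its peri C–H should act as the large group as in 1-tetralone, so the (R)-catalyst should deliver hydride to give the (S)-carbinol.

**Step 6**
Reactants: 7 (1S)-7-ethyl-3,4,4-trimethyl-1,4-dihydronaphthalen-1-ol; 8 1,1-dimethoxy-N,N-dimethylethanamine
Product: 10 2-[(2R)-6-ethyl-1,1,2-trimethyl-1,2-dihydronaphthalen-2-yl]-N,N-dimethylacetamide, via ketene N,O-acetal 9 (not isolated)
Conditions: 8 (4 equiv), xylene, 140 °C, MeOH distilled off
Reagents that add atoms: none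
Why: Eschenmoser–Claisen rearrangement, in which acetal exchange gives the ketene N,O-acetal and its [3,3]-sigmatropic shift forms the C–C bond on the ring face that carried the C–O bond, so the carbinol configuration is relayed to the methyl-bearing quaternary carbon under neutral conditions that spare the acid-labile benzylic allylic alcohol.

**Step 7**
Reactants: 10 2-[(2R)-6-ethyl-1,1,2-trimethyl-1,2-dihydronaphthalen-2-yl]-N,N-dimethylacetamide
Product: 11 2-[(2R)-6-ethyl-1,1,2-trimethyl-1,2-dihydronaphthalen-2-yl]acetaldehyde
Conditions: Cp2Zr(H)Cl (1.5 equiv), THF, 23 °C; water/silica work-up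
Reagents that add atoms: water, O
Why: Hydrozirconation of the tertiary amide by Cp2Zr(H)Cl stops at the aldehyde oxidation level, the adduct being hydrolysed on work-up, and the hindered cis-disubstituted styrene should react far more slowly than the amide.

**Step 8**
Reactants: 11 2-[(2R)-6-ethyl-1,1,2-trimethyl-1,2-dihydronaphthalen-2-yl]acetaldehyde
Product: 12 (2R)-6-ethyl-1,1,2-trimethyl-2-(prop-2-en-1-yl)-1,2-dihydronaphthalene
Conditions: Ph3PCH3Br (1.5 equiv), KOtBu (1.4 equiv), THF, 0 °C to 23 °C
Reagents that add atoms: methyltriphenylphosphonium bromide, C[P+](c1ccccc1)(c1ccccc1)c1ccccc1.[Br-]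
Why: Wittig methylenation of an aldehyde whose α-carbon carries no stereocentre turns the two-carbon chain into the allyl group needed for the later ring closure.

**Step 9**
Reactants: 12 (2R)-6-ethyl-1,1,2-trimethyl-2-(prop-2-en-1-yl)-1,2-dihydronaphthalene
Product: 13 (3S)-1,2-epoxy-7-ethyl-3,4,4-trimethyl-3-(prop-2-en-1-yl)-1,2,3,4-tetrahydronaphthalene (epoxide configuration undefined)
Conditions: (R,R)-(salen)MnCl, [N,N′-bis(3,5-di-tert-butylsalicylidene)-1,2-cyclohexanediaminato]manganese chloride (3 mol %), aq. NaOCl (pH 11.3), 4-phenylpyridine N-oxide (15 mol %), CH2Cl2, 0 °C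
Reagents that add atoms: sodium hypochlorite, [Na+].[O-]Cl
Why: Jacobsen–Katsuki epoxidation is chosen for chemoselectivity, because the manganese oxo species epoxidises a cis-disubstituted aryl-conjugated alkene far faster than an isolated monosubstituted alkene such as the allyl group; the epoxide configuration is of no consequence.

**Step 10**
Reactants: 13 (3S)-1,2-epoxy-7-ethyl-3,4,4-trimethyl-3-(prop-2-en-1-yl)-1,2,3,4-tetrahydronaphthalene
Product: 14 (3S)-7-ethyl-3,4,4-trimethyl-3-(prop-2-en-1-yl)-3,4-dihydronaphthalen-2(1H)-one
Conditions: ZnI2 (20 mol %), toluene, 23 °C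
Reagents that add atoms: none
Why: Meinwald rearrangement, in which the Lewis acid opens the epoxide at the benzylic carbon and the pseudo-axial C2 hydride, aligned with the empty benzylic orbital while the ring C2–C3 bond is not, shifts to give the 2-tetralone and not the ring-contracted aldehyde.

**Step 11**
Reactants: 14 (3S)-7-ethyl-3,4,4-trimethyl-3-(prop-2-en-1-yl)-3,4-dihydronaphthalen-2(1H)-one
Product: 16 (3S)-2-bromo-7-ethyl-3,4,4-trimethyl-3-(prop-2-en-1-yl)-3,4-dihydronaphthalene-1-carbaldehyde, via iminium bromide 15 (not isolated)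
Conditions: PBr3 (2.7 equiv), DMF (3 equiv), CHCl3, 0 °C to 60 °C; then ice-water
Reagents that add atoms: N,N-dimethylformamide, CN(C)C=O; phosphorus tribromide, BrP(Br)Br; water, O
Why: Vilsmeier–Haack bromoformylation, in which the ketone can enolise only towards the benzylic C1 because C3 is quaternary, so the bromoiminium reagent formylates C1 and the enol oxygen at C2 is replaced by bromide, giving a single β-bromo enal after hydrolysis of the iminium salt.

**Step 12**
Reactants: 16 (3S)-2-bromo-7-ethyl-3,4,4-trimethyl-3-(prop-2-en-1-yl)-3,4-dihydronaphthalene-1-carbaldehyde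
Product: 17 (1R)-1-[(3S)-2-bromo-7-ethyl-3,4,4-trimethyl-3-(prop-2-en-1-yl)-3,4-dihydronaphthalen-1-yl]prop-2-en-1-ol
Conditions: divinylzinc (1.5 equiv, salt-free solution), (+)-MIB [(2R)-3-exo-morpholinoisoborneol] (10 mol %), toluene, −20 °C to 0 °C; aqueous work-up
Reagents that add atoms: divinylzinc, C=C[Zn]C=C
Why: Amino-alcohol-catalysed organozinc addition to the aldehyde is under catalyst control, needed because the quaternary centre is too remote to bias the aldehyde faces, and the ligand enantiomer opposite to the one that delivers to the Si face of benzaldehyde should add the vinyl group to the Re face and give the (R)-carbinol.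

**Step 13**
Reactants: 17 (1R)-1-[(3S)-2-bromo-7-ethyl-3,4,4-trimethyl-3-(prop-2-en-1-yl)-3,4-dihydronaphthalen-1-yl]prop-2-en-1-ol; 18 carbon monoxide
Product: 19 (1R,4S)-8-ethyl-1-ethenyl-4,5,5-trimethyl-4-(prop-2-en-1-yl)-4,5-dihydronaphtho[1,2-c]furan-3(1H)-one
Conditions: Pd(PPh3)4 (10 mol %), CO (1 atm), i-Pr2NEt (2 equiv), DMF, 80 °C
Reagents that add atoms: none
Why: Zerovalent palladium adds oxidatively to the C–Br bond of the tetrasubstituted vinyl bromide, CO inserts into the vinyl–palladium bond, and the secondary hydroxyl held cis on the same double bond attacks the acylpalladium to release the butenolide and zerovalent palladium, HBr being taken up by the amine. The closest known reaction type is the palladium-catalysed carbonylative lactonisation of γ-hydroxy vinyl halides and triflates to butenolides. The lactone ring closes by a 5-exo-trig acyl substitution of oxygen on the acyl carbon, so the C3a–C3 and C3–O2 bonds are formed in one operation. No stereocentre is created; the carbinol C–O bond is not broken, so its R configuration is carried into C1 of 19, and the hindered amine base is chosen so that the acidic O-methine C–H of the vinyl butenolide is not removed. The step needs carbonylation to win over Heck-type insertion: from the vinylpalladium only 4-exo or 5-endo insertions into the allyl or vinyl group are open, and under CO it is converted quickly into the acyl species, whose alcoholysis by the hydroxyl five atoms away should outrun 5-exo acylpalladation of the alkenes. Carbon monoxide is small enough to reach the carbon beside the quaternary centre, where larger coupling partners would be blocked.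

**Step 14**
Reactants: 19 (1R,4S)-8-ethyl-1-ethenyl-4,5,5-trimethyl-4-(prop-2-en-1-yl)-4,5-dihydronaphtho[1,2-c]furan-3(1H)-one
Product: 20 (1R,3aR,4R,9bS)-8-ethyl-1-ethenyl-4,5,5-trimethyl-4-(prop-2-en-1-yl)-3a,4,5,9b-tetrahydronaphtho[1,2-c]furan-3(1H)-one
Conditions: SmI2 (2.5 equiv), MeOH (10 equiv), THF, −20 °C to 23 °C (HMPA added if the reduction stalls)
Reagents that add atoms: none
Why: Electron-transfer conjugate reduction of the aryl-conjugated butenolide by SmI2 leaves the isolated vinyl and allyl groups untouched; the benzylic carbon C9b is protonated on the face opposite the C1 vinyl and C4 allyl groups, which lie on one face of the flat tricycle, and protonation of the samarium enolate at C3a on the same face gives the cis-fused lactone, while the ring C1–O bond, lying in the nodal plane of the π system, should resist reductive cleavage.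

**Step 15**
Reactants: 20 (1R,3aR,4R,9bS)-8-ethyl-1-ethenyl-4,5,5-trimethyl-4-(prop-2-en-1-yl)-3a,4,5,9b-tetrahydronaphtho[1,2-c]furan-3(1H)-one
Product: 21 tetracyclic cycloheptene lactone (20 with the vinyl CH and the allyl CH joined as a ring cis-CH=CH)
Conditions: second-generation Grubbs catalyst (5 mol %), toluene (0.005 M), 80 °C
Reagents that add atoms: none
Why: Ring-closing metathesis joins the C1 vinyl and C4 allyl groups, which the cis ring fusion now holds on the same face within reach of each other, into the cis-cycloheptene with loss of ethene.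

**Step 16**
Reactants: 21 tetracyclic cycloheptene lactone
Product: 24 6,8-didebromosalimabromide (the tetracyclic enone lactone without bromine), via allylic hydroperoxide 22 (not isolated), via peroxyacetate 23 (not isolated)
Conditions: O2, tetraphenylporphyrin (1 mol %), visible light, Ac2O (2 equiv), pyridine (2 equiv), DMAP (5 mol %), CH2Cl2, 0 °C to 23 °C
Reagents that add atoms: dioxygen, O=O
Why: Schenck ene reaction of singlet oxygen at the cis-disubstituted ring alkene should bond oxygen to the alkene carbon next to the O-methine and take hydrogen from the allylic CH2, because the only other allylic hydrogen sits on the bridgehead O-methine and cannot align with the π bond, and acetylation of the hydroperoxide followed by pyridine-induced loss of acetate (Kornblum–DeLaMare-type dehydration) gives the transposed enone in the same flask, erasing the undefined peroxide-bearing centre.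

**Step 17**
Reactants: 24 6,8-didebromosalimabromide
Product: 25 salimabromide
Conditions: Br2 (2.2 equiv), AgO2CCF3 (2.2 equiv), CF3CO2H, 0 °C, dark
Reagents that add atoms: bromine, BrBr
Why: Electrophilic aromatic bromination by the acyl hypobromite formed from Br2 and AgO2CCF3 should take both positions ortho to the ethyl group (C6, also para to the benzylic ring carbon, and C8), which are doubly alkyl-activated, whereas C5 is singly activated and shielded by the gem-dimethyl group, and the electron-poor enone in acidic medium should not compete.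

**Compound list**
1 | ethylbenzene | CCc1ccccc1 | starting material
2 | 5,5-dimethyldihydrofuran-2(3H)-one | CC1(C)CCC(=O)O1 | starting material
3 | 7-ethyl-4,4-dimethyl-3,4-dihydronaphthalen-1(2H)-one | CCc1ccc2c(c1)C(=O)CCC2(C)C | intermediate
4 | 7-ethyl-4,4-dimethylnaphthalen-1(4H)-one | CCc1ccc2c(c1)C(=O)C=CC2(C)C | intermediate
5 | [(7-ethyl-3,4,4-trimethyl-3,4-dihydronaphthalen-1-yl)oxy]trimethylsilane, racemic at C3 | CCc1ccc2c(c1)C(O[Si](C)(C)C)=CC(C)C2(C)C | intermediate
6 | 7-ethyl-3,4,4-trimethylnaphthalen-1(4H)-one | CCc1ccc2c(c1)C(=O)C=C(C)C2(C)C | intermediate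
7 | (1S)-7-ethyl-3,4,4-trimethyl-1,4-dihydronaphthalen-1-ol | CCc1ccc2c(c1)[C@@H](O)C=C(C)C2(C)C | intermediate
8 | 1,1-dimethoxy-N,N-dimethylethanamine | CC(OC)(OC)N(C)C | starting material
9 | ketene N,O-acetal, 1-{[(1S)-7-ethyl-3,4,4-trimethyl-1,4-dihydronaphthalen-1-yl]oxy}-N,N-dimethylethen-1-amine | CCc1ccc2c(c1)[C@@H](OC(=C)N(C)C)C=C(C)C2(C)C | intermediate (not isolated)
10 | 2-[(2R)-6-ethyl-1,1,2-trimethyl-1,2-dihydronaphthalen-2-yl]-N,N-dimethylacetamide | CCc1ccc2c(c1)C=C[C@@](C)(CC(=O)N(C)C)C2(C)C | intermediate
11 | 2-[(2R)-6-ethyl-1,1,2-trimethyl-1,2-dihydronaphthalen-2-yl]acetaldehyde | CCc1ccc2c(c1)C=C[C@@](C)(CC=O)C2(C)C | intermediate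
12 | (2R)-6-ethyl-1,1,2-trimethyl-2-(prop-2-en-1-yl)-1,2-dihydronaphthalene | CCc1ccc2c(c1)C=C[C@@](C)(CC=C)C2(C)C | intermediate
13 | (3S)-1,2-epoxy-7-ethyl-3,4,4-trimethyl-3-(prop-2-en-1-yl)-1,2,3,4-tetrahydronaphthalene, epoxide configuration undefined | CCc1ccc2c(c1)C1OC1[C@@](C)(CC=C)C2(C)C | intermediate
14 | (3S)-7-ethyl-3,4,4-trimethyl-3-(prop-2-en-1-yl)-3,4-dihydronaphthalen-2(1H)-one | CCc1ccc2c(c1)CC(=O)[C@@](C)(CC=C)C2(C)C | intermediate
15 | iminium bromide, N-{[(3S)-2-bromo-7-ethyl-3,4,4-trimethyl-3-(prop-2-en-1-yl)-3,4-dihydronaphthalen-1-yl]methylidene}-N-methylmethanaminium bromide | CCc1ccc2c(c1)C(C=[N+](C)C)=C(Br)[C@@](C)(CC=C)C2(C)C.[Br-] | intermediate (not isolated)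
16 | (3S)-2-bromo-7-ethyl-3,4,4-trimethyl-3-(prop-2-en-1-yl)-3,4-dihydronaphthalene-1-carbaldehyde | CCc1ccc2c(c1)C(C=O)=C(Br)[C@@](C)(CC=C)C2(C)C | intermediate
17 | (1R)-1-[(3S)-2-bromo-7-ethyl-3,4,4-trimethyl-3-(prop-2-en-1-yl)-3,4-dihydronaphthalen-1-yl]prop-2-en-1-ol | CCc1ccc2c(c1)C([C@H](O)C=C)=C(Br)[C@@](C)(CC=C)C2(C)C | intermediate
18 | carbon monoxide | [C-]#[O+] | starting material
19 | (1R,4S)-8-ethyl-1-ethenyl-4,5,5-trimethyl-4-(prop-2-en-1-yl)-4,5-dihydronaphtho[1,2-c]furan-3(1H)-one | CCc1ccc2c(c1)C1=C(C(=O)O[C@@H]1C=C)[C@@](C)(CC=C)C2(C)C | intermediate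
20 | (1R,3aR,4R,9bS)-8-ethyl-1-ethenyl-4,5,5-trimethyl-4-(prop-2-en-1-yl)-3a,4,5,9b-tetrahydronaphtho[1,2-c]furan-3(1H)-one | CCc1ccc2c(c1)[C@H]1[C@@H](C=C)OC(=O)[C@H]1[C@@](C)(CC=C)C2(C)C | intermediate
21 | tetracyclic cycloheptene lactone: cis-lactone of 20 in which the O-methine and the quaternary carbon are bridged by CH=CH–CH2 (alkene next to the O-methine); H at O-methine, benzylic and α-carbons all cis | CCc1ccc2c(c1)[C@H]1[C@@H]3OC(=O)[C@H]1[C@@](C)(CC=C3)C2(C)C | intermediate
22 | allylic hydroperoxide: OOH on the ring carbon next to the O-methine, double bond moved next to the quaternary carbon | CCc1ccc2c(c1)[C@H]1[C@@H]3OC(=O)[C@H]1[C@@](C)(C=CC3OO)C2(C)C | intermediate (not isolated)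
23 | peroxyacetate of 22 | CCc1ccc2c(c1)[C@H]1[C@@H]3OC(=O)[C@H]1[C@@](C)(C=CC3OOC(C)=O)C2(C)C | intermediate (not isolated)
24 | 6,8-didebromosalimabromide (tetracyclic enone lactone without bromine) | CCc1ccc2c(c1)[C@H]1[C@@H]3OC(=O)[C@H]1[C@@](C)(C=CC3=O)C2(C)C | intermediate
25 | salimabromide | CCc1c(Br)cc2c(c1Br)[C@H]1[C@@H]3OC(=O)[C@H]1[C@@](C)(C=CC3=O)C2(C)C | target

**Step count and risks**
Total step count: 17. Longest linear sequence: 17 steps, from ethylbenzene.

Steps most likely to fail:

Step 13 (key step). Oxidative addition at a tetrasubstituted vinyl bromide flanked by a quaternary carbon may be slow, which would let protodebromination or insertion of the acylpalladium into the allyl group compete with alcoholysis; the product could also lose its O-methine configuration by base-induced deprotonation. Fallback, setting out from 17: the hydroxyl is deprotonated with n-BuLi (1 equiv) and the bromide exchanged with t-BuLi (2 equiv) in THF at −78 °C, and the vinyllithium alkoxide is quenched with CO2 to give, after acidification, (3S)-7-ethyl-1-[(1R)-1-hydroxyprop-2-en-1-yl]-3,4,4-trimethyl-3-(prop-2-en-1-yl)-3,4-dihydronaphthalene-2-carboxylic acid F1. This acid should lactonise on standing or with EDC·HCl/DMAP, and the route is rejoined at 19.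

Step 14. Protonation at the benzylic carbon may show poor facial selectivity, and electron transfer could instead cleave the allylic lactone C–O bond or, through the alkoxide formed, shift the vinyl double bond into conjugation. Fallback, setting out from 19: a polar hydride addition in place of electron transfer, with Cu(OAc)2·H2O (5 mol %), 1,2-bis(diphenylphosphino)benzene and (EtO)2MeSiH in toluene at 23 °C, should deliver hydride to the benzylic carbon from the face opposite the vinyl and allyl groups and give the diethoxy(methyl)silyl ketene acetal of 20, F2. Hydrolysis of this isolable intermediate with aqueous acetic acid in THF at 0 °C protonates the α-carbon from the convex face, and the route is rejoined at 20.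

Step 16. The cis-disubstituted alkene may react too slowly with singlet oxygen, so that sensitiser bleaching, incomplete conversion or loss of regiocontrol in the hydrogen abstraction take over. Fallback, setting out from 21: epoxidation with mCPBA (NaHCO3, CH2Cl2, 0 °C) gives the ring epoxide F3. Opening with PhSeNa (from PhSeSePh and NaBH4, EtOH, 60 °C) at the epoxide carbon remote from the O-methine gives the hydroxy selenide F4. Oxidation with H2O2 (THF, 0 °C to 23 °C) gives the selenoxide F5, which eliminates away from the carbinol to the allylic alcohol F6. Dess–Martin periodinane (CH2Cl2, 23 °C) then oxidises F6 to the enone, and the route is rejoined at 24.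

**Further compounds**
F1 | step 13 | (3S)-7-ethyl-1-[(1R)-1-hydroxyprop-2-en-1-yl]-3,4,4-trimethyl-3-(prop-2-en-1-yl)-3,4-dihydronaphthalene-2-carboxylic acid | CCc1ccc2c(c1)C([C@H](O)C=C)=C(C(=O)O)[C@@](C)(CC=C)C2(C)C
F2 | step 14 | diethoxy(methyl)silyl ketene acetal of 20 (C3=C3a double bond, silyloxy group on C3, benzylic H as in 20) | CCc1ccc2c(c1)[C@H]1[C@@H](C=C)OC(O[Si](C)(OCC)OCC)=C1[C@@](C)(CC=C)C2(C)C
F3 | step 16 | epoxide of 21 at the ring CH=CH, epoxide configuration undefined | CCc1ccc2c(c1)[C@H]1[C@@H]3OC(=O)[C@H]1[C@@](C)(CC4OC43)C2(C)C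
F4 | step 16 | hydroxy selenide: OH on the carbon next to the O-methine, SePh on the next carbon | CCc1ccc2c(c1)[C@H]1[C@@H]3OC(=O)[C@H]1[C@@](C)(CC([Se]c4ccccc4)C3O)C2(C)C
F5 | step 16 | selenoxide of F4 | CCc1ccc2c(c1)[C@H]1[C@@H]3OC(=O)[C@H]1[C@@](C)(CC([Se](=O)c4ccccc4)C3O)C2(C)C
F6 | step 16 | allylic alcohol: OH on the carbon next to the O-methine, double bond next to the quaternary carbon | CCc1ccc2c(c1)[C@H]1[C@@H]3OC(=O)[C@H]1[C@@](C)(C=CC3O)C2(C)C
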